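**Plan**

- Numbering: ring A is C1 (CO2H), C2 (heptyl), C3, C4 (OMe), C5, C6 (O to ring B); ring B is C1' (CO2H), C2' (OH), C3', C4' (O to ring A), C5' (OMe), C6' (heptyl).
- Retrosynthesis: the two benzyl groups come off last; the C1–CO2H bond and the C4 O–CH3 bond are cut; ring A is then opened at C4–C5, C1–C6 and C3–C4 into 3-heptylcyclobutenone and the ethynyl ether of ring B. Ring B is cut at C1'–C6', C5'–C6' and C3'–C4' into octanal, benzyl acetoacetate and benzyl methoxyacetate.
- Enabling feature: in ring A the heptyl group (C2), the C4 oxygen and the C6 ether oxygen are mutually meta, with C3 and C5 unsubstituted. This 5-alkylresorcinol diether pattern is what a vinylketene (C1–C4) and an ynol ether (C5, C6) assemble, so the diaryl ether oxygen can enter as the oxygen of an aryl ethynyl ether.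
- Forward order: ring B is made first (Knoevenagel, Michael–Dieckmann, aromatization) and its C4' hydroxyl is converted to O–C≡CH. Ring A is then grown on that alkyne, followed by O-methylation, C1 formylation, oxidation and hydrogenolysis.
- Stereochemistry: the target has no stereocentre; sp3 centres in intermediates are racemic and disappear on aromatization.

Key step: step 11

Remark: alkene-isomer, tautomer and diastereomer mixtures met along the way converge on aromatic compounds and are carried on unseparated.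

**Route**

Step 1
Reactants: 1 non-1-yne; 2 trichloroacetyl chloride
Product: 4 4,4-dichloro-3-heptylcyclobut-2-en-1-one, via dichloroketene 3 (not isolated)
Conditions: Zn–Cu couple, Et2O/DME, reflux, slow addition of 2
Reagents that add atoms: none
Why: Zinc dechlorination of 2 generates dichloroketene, whose [2+2] cycloaddition to a terminal alkyne joins the ketene carbonyl carbon to the unsubstituted alkyne carbon, the standard entry to 3-alkyl-4,4-dichlorocyclobutenones.

Step 2
Reactants: 4 4,4-dichloro-3-heptylcyclobut-2-en-1-one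
Product: 5 3-heptylcyclobut-2-en-1-one
Conditions: Zn dust, AcOH, TMEDA, EtOH, 0 °C to rt
Reagents that add atoms: none
Why: Reductive dechlorination of an α,α-dichloroketone by zinc and acetic acid, buffered by TMEDA so that the strained enone should survive.

Step 3
Reactants: 6 methoxyacetyl chloride; 7 benzyl alcohol
Product: 8 benzyl methoxyacetate
Conditions: pyridine, CH2Cl2, 0 °C to rt
Reagents that add atoms: none
Why: Acylation of an alcohol by an acid chloride; the benzyl ester is chosen so that the later Dieckmann closure expels benzyl oxide and cannot scramble the ring B ester.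

Step 4
Reactants: 9 octanal; 10 benzyl acetoacetate
Product: 11 benzyl 2-acetyldec-2-enoate (E/Z mixture)
Conditions: piperidine (cat.), AcOH (cat.), 4 Å MS, CH2Cl2, 0 °C
Reagents that add atoms: none
Why: Knoevenagel condensation (forms C1'–C6'), kept cold and at 1:1 stoichiometry so that it should stop at the alkylidene stage.

Step 5
Reactants: 8 benzyl methoxyacetate; 11 benzyl 2-acetyldec-2-enoate
Product: 13 benzyl 6-heptyl-5-methoxy-2,4-dioxocyclohexane-1-carboxylate, via Michael adduct 12 (not isolated)
Conditions: LDA, THF, −78 °C (8, then 11); then KOtBu, −78 °C to rt; aq. HCl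
Reagents that add atoms: none
Why: Michael addition of the lithium ester enolate to the doubly activated alkene (C5'–C6'), then Dieckmann condensation of the acetyl methyl group onto the methoxyacetate ester (C3'–C4'), driven by formation of the 1,3-dione enolate; this classical dihydroresorcylate construction fixes the methoxy group next to the heptyl-bearing carbon.

Step 6
Reactants: 13 benzyl 6-heptyl-5-methoxy-2,4-dioxocyclohexane-1-carboxylate
Product: 15 benzyl 6-heptyl-2,4-dihydroxy-5-methoxybenzoate, via bromodione 14 (not isolated)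
Conditions: Br2 (1.0 equiv), DMF, 0 °C, then 60 °C
Reagents that add atoms: none
Why: Bromination–dehydrobromination aromatization of a 2,4-dioxocyclohexanecarboxylate, the usual way to 6-alkylresorcylate esters; a single equivalent of bromine should limit bromination of the electron-rich product.

Step 7
Reactants: 15 benzyl 6-heptyl-2,4-dihydroxy-5-methoxybenzoate
Product: 16 benzyl 4-(ethenyloxy)-6-heptyl-2-hydroxy-5-methoxybenzoate
Conditions: 2,4,6-trivinylcyclotriboroxane–pyridine complex (0.4 equiv), Cu(OAc)2 (1 equiv), pyridine, CH2Cl2, rt, air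
Reagents that add atoms: 2,4,6-trivinylcyclotriboroxane–pyridine complex, C=CB1OB(C=C)OB(C=C)O1.c1ccncc1
Why: Copper-mediated Chan–Lam O-vinylation of a phenol, expected at the C4' hydroxyl because the C2' hydroxyl is hydrogen-bonded to the ester carbonyl and much less nucleophilic.

Step 8
Reactants: 16 benzyl 4-(ethenyloxy)-6-heptyl-2-hydroxy-5-methoxybenzoate
Product: 17 benzyl 2-(benzyloxy)-4-(ethenyloxy)-6-heptyl-5-methoxybenzoate
Conditions: BnBr, K2CO3, DMF, 50 °C
Reagents that add atoms: benzyl bromide, BrCc1ccccc1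
Why: Williamson etherification of the chelated phenol under carbonate/DMF conditions, which the base-stable vinyl ether should tolerate.

Step 9
Reactants: 17 benzyl 2-(benzyloxy)-4-(ethenyloxy)-6-heptyl-5-methoxybenzoate
Product: 19 benzyl 2-(benzyloxy)-4-[(Z)-2-bromoethenyl]oxy-6-heptyl-5-methoxybenzoate, via dibromide 18 (not isolated)
Conditions: Br2 (1.0 equiv), CH2Cl2, −78 °C; then DBU, −78 °C to rt
Reagents that add atoms: bromine, BrBr
Why: Bromine addition to the enol ether (much faster than arene bromination at −78 °C) followed by E2 loss of HBr, the classical bromination–dehydrobromination of vinyl ethers to storable 2-bromovinyl ethers.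

Step 10
Reactants: 19 benzyl 2-(benzyloxy)-4-[(Z)-2-bromoethenyl]oxy-6-heptyl-5-methoxybenzoate
Product: 20 benzyl 2-(benzyloxy)-4-(ethynyloxy)-6-heptyl-5-methoxybenzoate
Conditions: KOtBu (2.2 equiv), THF, −78 to 0 °C; cold aq. NH4Cl; crude product used at once
Reagents that add atoms: none
Why: Anti E2 dehydrobromination of a 2-bromovinyl ether to the 1-alkynyl ether, the classical route to aryloxyacetylenes, in which any E or 1-bromo isomer from step 9 converges on the same alkyne and the bulky alkoxide should spare the di-ortho-substituted benzyl benzoate.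

Step 11
Reactants: 20 benzyl 2-(benzyloxy)-4-(ethynyloxy)-6-heptyl-5-methoxybenzoate; 5 3-heptylcyclobut-2-en-1-one
Product: 25 benzyl 2-(benzyloxy)-6-heptyl-4-(3-heptyl-5-hydroxyphenoxy)-5-methoxybenzoate, via vinylketene 21 (not isolated), via vinylcyclobutenone 22 (not isolated), via dienylketene 23 (not isolated), via cyclohexadienone 24 (not isolated)
Conditions: 20 (1.0 equiv), 5 (1.5 equiv, added in portions), toluene, 80 °C then 110 °C, argon, sealed tube
Reagents that add atoms: none
Why: Thermal Danheiser benzannulation: 4π electrocyclic opening of 5 gives vinylketene 21, which adds [2+2] across the alkyne of 20 (forming C4–C5 and C1–C6) to give 4-vinylcyclobutenone 22, and a second 4π opening gives dienylketene 23. Ring A is then closed by 6π electrocyclization of 23 between the ketene carbon and the terminal methylene (C3–C4), and cyclohexadienone 24 tautomerizes to phenol 25. The closest known reaction is the same cascade of 3-alkylcyclobutenones with alkoxy- and siloxyacetylenes, which gives 5-alkylresorcinol monoethers; an aryloxyacetylene is a less electron-rich member of the same ynol ether class. No stereocentre remains in the product, since the single sp3 centre of 22 is racemic and is lost on ring opening. The selectivity needed is the orientation of the [2+2] step, and the polarization of the ynol ether secures it: its nucleophilic CH carbon bonds to the ketene carbonyl carbon, so the aryloxy group ends up meta to the new hydroxyl and the heptyl group meta to both. The conditions are neutral and metal-free, so the benzyl ester and benzyl ether of ring B should pass through unchanged.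

Step 12
Reactants: 25 benzyl 2-(benzyloxy)-6-heptyl-4-(3-heptyl-5-hydroxyphenoxy)-5-methoxybenzoate
Product: 26 benzyl 2-(benzyloxy)-6-heptyl-4-(3-heptyl-5-methoxyphenoxy)-5-methoxybenzoate
Conditions: MeI, K2CO3, acetone, reflux
Reagents that add atoms: iodomethane, CI
Why: Williamson O-methylation of the only free phenol.

Step 13
Reactants: 26 benzyl 2-(benzyloxy)-6-heptyl-4-(3-heptyl-5-methoxyphenoxy)-5-methoxybenzoate
Product: 27 benzyl 2-(benzyloxy)-4-(2-formyl-3-heptyl-5-methoxyphenoxy)-6-heptyl-5-methoxybenzoate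
Conditions: POCl3, DMF, 0 to 60 °C; then H2O, 0 °C to rt
Reagents that add atoms: N,N-dimethylformamide, CN(C)C=O; water, O
Why: Vilsmeier–Haack formylation, expected at C1 of ring A (para to the methoxy group, ortho to heptyl) as in 5-alkylresorcinol dimethyl ethers, because the aryloxy oxygen is a weaker donor (it is conjugated to the ring B ester) and ring B is deactivated by that ester.

Step 14
Reactants: 27 benzyl 2-(benzyloxy)-4-(2-formyl-3-heptyl-5-methoxyphenoxy)-6-heptyl-5-methoxybenzoate
Product: 28 2-[5-(benzyloxy)-4-(benzyloxycarbonyl)-3-heptyl-2-methoxyphenoxy]-6-heptyl-4-methoxybenzoic acid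
Conditions: NaClO2, NaH2PO4, 2-methylbut-2-ene, t-BuOH/THF/H2O, 0 °C to rt
Reagents that add atoms: sodium chlorite, [Na+].[O-]Cl=O
Why: Pinnick oxidation of a hindered, electron-rich benzaldehyde, with the alkene scavenger trapping hypochlorous acid so that the arenes should not be chlorinated.

Step 15
Reactants: 28 2-[5-(benzyloxy)-4-(benzyloxycarbonyl)-3-heptyl-2-methoxyphenoxy]-6-heptyl-4-methoxybenzoic acid
Product: 29 4-(2-carboxy-3-heptyl-5-methoxyphenoxy)-6-heptyl-2-hydroxy-5-methoxybenzoic acid (target)
Conditions: H2 (1 atm), Pd/C (10%), EtOAc, rt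
Reagents that add atoms: none
Why: Catalytic hydrogenolysis cleaves the benzyl ester and the benzyl ether together under neutral conditions, which should avoid decarboxylation of the two electron-rich benzoic acids.

**Compound list**

1 | non-1-yne | CCCCCCCC#C | starting material
2 | trichloroacetyl chloride | O=C(Cl)C(Cl)(Cl)Cl | starting material
3 | dichloroketene | ClC(Cl)=C=O | intermediate (not isolated)
4 | 4,4-dichloro-3-heptylcyclobut-2-en-1-one | CCCCCCCC1=CC(=O)C1(Cl)Cl | intermediate
5 | 3-heptylcyclobut-2-en-1-one | CCCCCCCC1=CC(=O)C1 | intermediate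
6 | methoxyacetyl chloride | COCC(=O)Cl | starting material
7 | benzyl alcohol | OCc1ccccc1 | starting material
8 | benzyl methoxyacetate | COCC(=O)OCc1ccccc1 | intermediate
9 | octanal | CCCCCCCC=O | starting material
10 | benzyl acetoacetate | CC(=O)CC(=O)OCc1ccccc1 | starting material
11 | benzyl 2-acetyldec-2-enoate (E/Z mixture) | CCCCCCCC=C(C(C)=O)C(=O)OCc1ccccc1 | intermediate
12 | dibenzyl 2-acetyl-3-heptyl-4-methoxypentanedioate (racemic diastereomer mixture) | CCCCCCCC(C(OC)C(=O)OCc1ccccc1)C(C(C)=O)C(=O)OCc1ccccc1 | intermediate (not isolated)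
13 | benzyl 6-heptyl-5-methoxy-2,4-dioxocyclohexane-1-carboxylate (racemic, diastereomers and enol tautomers) | CCCCCCCC1C(OC)C(=O)CC(=O)C1C(=O)OCc1ccccc1 | intermediate
14 | benzyl 3-bromo-6-heptyl-5-methoxy-2,4-dioxocyclohexane-1-carboxylate (racemic mixture) | CCCCCCCC1C(OC)C(=O)C(Br)C(=O)C1C(=O)OCc1ccccc1 | intermediate (not isolated)
15 | benzyl 6-heptyl-2,4-dihydroxy-5-methoxybenzoate | CCCCCCCc1c(OC)c(O)cc(O)c1C(=O)OCc1ccccc1 | intermediate
16 | benzyl 4-(ethenyloxy)-6-heptyl-2-hydroxy-5-methoxybenzoate | CCCCCCCc1c(OC)c(OC=C)cc(O)c1C(=O)OCc1ccccc1 | intermediate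
17 | benzyl 2-(benzyloxy)-4-(ethenyloxy)-6-heptyl-5-methoxybenzoate | CCCCCCCc1c(OC)c(OC=C)cc(OCc2ccccc2)c1C(=O)OCc1ccccc1 | intermediate
18 | benzyl 2-(benzyloxy)-4-(1,2-dibromoethoxy)-6-heptyl-5-methoxybenzoate (racemic) | CCCCCCCc1c(OC)c(OC(Br)CBr)cc(OCc2ccccc2)c1C(=O)OCc1ccccc1 | intermediate (not isolated)
19 | benzyl 2-(benzyloxy)-4-[(Z)-2-bromoethenyl]oxy-6-heptyl-5-methoxybenzoate | CCCCCCCc1c(OC)c(O/C=C\Br)cc(OCc2ccccc2)c1C(=O)OCc1ccccc1 | intermediate
20 | benzyl 2-(benzyloxy)-4-(ethynyloxy)-6-heptyl-5-methoxybenzoate | CCCCCCCc1c(OC)c(OC#C)cc(OCc2ccccc2)c1C(=O)OCc1ccccc1 | intermediate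
21 | 3-methylidenedec-1-en-1-one (vinylketene) | CCCCCCCC(=C)C=C=O | intermediate (not isolated)
22 | benzyl 2-(benzyloxy)-6-heptyl-5-methoxy-4-{[4-(non-1-en-2-yl)-3-oxocyclobut-1-en-1-yl]oxy}benzoate (racemic) | O=C1C=C(Oc2cc(OCc3ccccc3)c(C(=O)OCc3ccccc3)c(CCCCCCC)c2OC)C1C(=C)CCCCCCC | intermediate (not isolated)
23 | benzyl 2-(benzyloxy)-6-heptyl-5-methoxy-4-{[(3E)-5-methylidene-1-oxododeca-1,3-dien-3-yl]oxy}benzoate (dienylketene) | O=C=C/C(Oc2cc(OCc3ccccc3)c(C(=O)OCc3ccccc3)c(CCCCCCC)c2OC)=C\C(=C)CCCCCCC | intermediate (not isolated)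
24 | benzyl 2-(benzyloxy)-6-heptyl-4-[(5-heptyl-3-oxocyclohexa-1,5-dien-1-yl)oxy]-5-methoxybenzoate | O=C1C=C(Oc2cc(OCc3ccccc3)c(C(=O)OCc3ccccc3)c(CCCCCCC)c2OC)C=C(CCCCCCC)C1 | intermediate (not isolated)
25 | benzyl 2-(benzyloxy)-6-heptyl-4-(3-heptyl-5-hydroxyphenoxy)-5-methoxybenzoate | CCCCCCCc1cc(O)cc(Oc2cc(OCc3ccccc3)c(C(=O)OCc3ccccc3)c(CCCCCCC)c2OC)c1 | intermediate
26 | benzyl 2-(benzyloxy)-6-heptyl-4-(3-heptyl-5-methoxyphenoxy)-5-methoxybenzoate | CCCCCCCc1cc(OC)cc(Oc2cc(OCc3ccccc3)c(C(=O)OCc3ccccc3)c(CCCCCCC)c2OC)c1 | intermediate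
27 | benzyl 2-(benzyloxy)-4-(2-formyl-3-heptyl-5-methoxyphenoxy)-6-heptyl-5-methoxybenzoate | CCCCCCCc1cc(OC)cc(Oc2cc(OCc3ccccc3)c(C(=O)OCc3ccccc3)c(CCCCCCC)c2OC)c1C=O | intermediate
28 | 2-[5-(benzyloxy)-4-(benzyloxycarbonyl)-3-heptyl-2-methoxyphenoxy]-6-heptyl-4-methoxybenzoic acid | CCCCCCCc1cc(OC)cc(Oc2cc(OCc3ccccc3)c(C(=O)OCc3ccccc3)c(CCCCCCC)c2OC)c1C(=O)O | intermediate
29 | 4-(2-carboxy-3-heptyl-5-methoxyphenoxy)-6-heptyl-2-hydroxy-5-methoxybenzoic acid | CCCCCCCc1cc(OC)cc(Oc2cc(O)c(C(=O)O)c(CCCCCCC)c2OC)c1C(=O)O | target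

**Count and risks**

Total steps: 15. Longest linear sequence: 12 steps (steps 4 to 15, from octanal and benzyl acetoacetate); steps 1–2 and step 3 are side branches.

Steps most likely to fail:

1. Step 11. The aryloxyalkyne is less electron-rich than the alkoxyalkynes usually used. It may oligomerize or add the product phenol before it captures the vinylketene, while the ketene dimerizes or acylates the product. Fallback: join the rings by C–O coupling instead. Setting out from 17, mild acid hydrolysis of the vinyl ether (aq. HCl, THF) would give benzyl 2-(benzyloxy)-6-heptyl-4-hydroxy-5-methoxybenzoate F1. Mono-Kumada coupling of 3,5-dibromoanisole with heptylmagnesium bromide (PdCl2(dppf), THF) would give 1-bromo-3-heptyl-5-methoxybenzene F2. Ullmann-type coupling of the two (CuI, N,N-dimethylglycine, Cs2CO3, dioxane, 90 °C) would give 26, where the route is rejoined.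

2. Step 10. Elimination may stall on isomers lacking an antiperiplanar H/Br pair, and the terminal ynol ether may hydrate or polymerize during work-up. Fallback: reach the alkyne through a dichlorovinyl ether. Setting out from 15, trichloroethylene and K2CO3 in DMF at 70 °C would give benzyl 4-{[(E)-1,2-dichloroethenyl]oxy}-6-heptyl-2-hydroxy-5-methoxybenzoate F3. Benzylation (BnBr, K2CO3, DMF) would give benzyl 2-(benzyloxy)-4-{[(E)-1,2-dichloroethenyl]oxy}-6-heptyl-5-methoxybenzoate F4. Treatment with n-BuLi (2.2 equiv, THF, −78 to −40 °C; elimination to the chloroalkynyl ether, then chlorine–lithium exchange) and a methanol quench at −78 °C would give 20, where the route is rejoined. The di-ortho-substituted benzoate is expected to resist addition at this temperature.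

3. Step 13. The electrophile may enter ortho to the methoxy group (para to the aryloxy group) or attack C3' of ring B, giving isomeric aldehydes. Fallback: fix the position by halogenation para to the free phenol before methylation. Setting out from 25, N-iodosuccinimide in MeCN at 0 °C would give benzyl 2-(benzyloxy)-6-heptyl-4-(3-heptyl-5-hydroxy-2-iodophenoxy)-5-methoxybenzoate F5. Methylation (MeI, K2CO3, acetone) would give benzyl 2-(benzyloxy)-6-heptyl-4-(3-heptyl-2-iodo-5-methoxyphenoxy)-5-methoxybenzoate F6. Iodine–magnesium exchange (i-PrMgCl·LiCl, THF, −20 °C) and carboxylation with CO2 would give 28, where the route is rejoined.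

**Further compounds**

F1 | step 11 | benzyl 2-(benzyloxy)-6-heptyl-4-hydroxy-5-methoxybenzoate | CCCCCCCc1c(OC)c(O)cc(OCc2ccccc2)c1C(=O)OCc1ccccc1
F2 | step 11 | 1-bromo-3-heptyl-5-methoxybenzene | CCCCCCCc1cc(Br)cc(OC)c1
F3 | step 10 | benzyl 4-{[(E)-1,2-dichloroethenyl]oxy}-6-heptyl-2-hydroxy-5-methoxybenzoate | CCCCCCCc1c(OC)c(O/C(Cl)=C\Cl)cc(O)c1C(=O)OCc1ccccc1
F4 | step 10 | benzyl 2-(benzyloxy)-4-{[(E)-1,2-dichloroethenyl]oxy}-6-heptyl-5-methoxybenzoate | CCCCCCCc1c(OC)c(O/C(Cl)=C\Cl)cc(OCc2ccccc2)c1C(=O)OCc1ccccc1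
F5 | step 13 | benzyl 2-(benzyloxy)-6-heptyl-4-(3-heptyl-5-hydroxy-2-iodophenoxy)-5-methoxybenzoate | CCCCCCCc1cc(O)cc(Oc2cc(OCc3ccccc3)c(C(=O)OCc3ccccc3)c(CCCCCCC)c2OC)c1I
F6 | step 13 | benzyl 2-(benzyloxy)-6-heptyl-4-(3-heptyl-2-iodo-5-methoxyphenoxy)-5-methoxybenzoate | CCCCCCCc1cc(OC)cc(Oc2cc(OCc3ccccc3)c(C(=O)OCc3ccccc3)c(CCCCCCC)c2OC)c1I
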